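- In a one-step world a catalyst counts with its whole charge and its order is one, so the first thing you ask of this flask is how much of the free catalyst charge is left to work once the impurity has taken its share.

| flask | substrate | reagent | free catalyst | impurity | remark |
|---|---|---|---|---|---|
| Thursday's | 0.050 M | 0.037 M | 50 µM | 14 µM | run made earlier |
| Saturday's | 0.050 M | 0.15 M | 50 µM | 14 µM | run made earlier |
| Sunday's | 0.050 M | 0.075 M | 100 µM | 14 µM | run made earlier |
| flask | 0.050 M | 0.0750 M | 50 µM | 14 µM |  |

- Thursday's (time / min: target / %, substrate / %): 4.00: 2.5, 97.2; 10.0: 5.8, 93.2; 20.0: 11.5, 88.5; 30.0: 16.5, 84.1; 40.0: 19.6, 80.4; 50.0: 22.8, 77.4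
- Saturday's (time / min: target / %, substrate / %): 10.0: 6.9, 93.3; 20.0: 12.6, 87.4; 25.0: 14.4, 85.0; 40.0: 20.7, 79.9; 50.0: 24.2, 76.5
- Sunday's (time / min: target / %, substrate / %): 10.0: 14.2, 86.1; 20.0: 22.9, 77.0; 30.0: 30.0, 69.9; 40.0: 34.5, 64.8; 50.0: 39.4, 60.3

(standard deviation of a reading: 0.3 percentage points)

- apparent order in reagent when 20% of the substrate are converted (percent change of the rate of making target for one percent more reagent charged)
- apparent order in free catalyst when 20% of the substrate are converted (percent change of the rate of making target for one percent more free catalyst charged)



- Reagent comes first because it shows which runs you may pair: Saturday's charge is 4.05 times Thursday's, yet at 50.0 min the target reads 24.2% on Saturday against 22.8% on Thursday, so I commit to an order of 0.0426 for the flask, small enough that you may set either run beside Sunday's.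
- Now suppose, as my own assumption, that impurity and free catalyst react completely at the outset, with the impurity as limiting reagent of that side reaction; the working fraction, the part of the catalyst charge the impurity leaves over, is then 72.0% in the flask and 86.0% on Sunday's charge.
- If the rate follows the working catalyst, one percent more charge gives one percent divided by the working fraction, so the flask's local catalyst order is 1.39.
- The first way to check this uses charges: Sunday's run holds twice the flask's catalyst charge, hence 2.39 times its working catalyst.
- The second way uses readings: Sunday's target reaches 22.9% at 20.0 min and Thursday's reaches 22.8% at 50.0 min, while Sunday's 14.2% at 10.0 min matches Saturday's 14.4% at 25.0 min, so both pairs read a time ratio of 2.50, which with readings good to 0.3 percentage points I take as agreeing with the first way.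
- Turned into an order, that ratio gives 1.32, lower than 1.39, and this is the way that cheats, because it averages from the flask's charge up to Sunday's, where one over the working fraction is 1.16; I keep 1.39.
- The forecast gave 0.12 for reagent, higher than my 0.0426, speaking of “near-saturation behaviour”, and 1.3 for catalyst, lower than my 1.39.
- The flask gives 0.045 for reagent and 1.4 for catalyst.

    substrate + free catalyst → catalyst intermediate A (k = 13000 /M/h)
    reagent + catalyst intermediate A → catalyst intermediate B (k = 1.20 × 10⁵ /M/h)
    catalyst intermediate B ⇌ by-product + catalyst intermediate C (K = 0.0100 M, k = 45000 /h)
    catalyst intermediate C ⇌ free catalyst + target (K = 0.0390 M, k = 70000 /h)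
    free catalyst + by-product ⇌ idle complex (K = 12.0 /M, k = 300 /M/h)
    free catalyst + impurity → spent catalyst (k = 2.20 × 10⁶ /M/h)

- By 0.150 h the flask's impurity stands at 0% and spent catalyst at 28.0% of the catalyst charged, leaving the working fraction of 72.0% in other forms, and spent catalyst still stands at 28.0% after 15.0 h. While that working fraction went round, free catalyst fell from 58.8% to 29.3% of the charge and catalyst intermediate B rose from 2.34% to 22.1%, and the flask's target reached 33.9% at 1.50 h.

(The runs stem from a simulated flask from invented constants; noise was put on by code.)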